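In a one-step world the exchange stops at the complex with one exchanged, and the share asked for is 100 percent in oak, elm, birch and cedar alike.

| flask | starting complex | incoming ligand | remark | time |
|---|---|---|---|---|
| violet | 42 mM | 1.05 equiv | run made earlier |  |
| blue | 28 mM | 1.05 equiv | run made earlier |  |
| red | 63 mM | 1.05 equiv | run made earlier |  |
| oak | 42 mM | 1.05 equiv (fed, over 15.0 min) | all but incoming ligand at the start; incoming ligand goes in evenly over 15.0 min, the run ends at 15 min | 15 min |
| elm | 42 mM (fed, over 15.0 min) | 1.05 equiv | a stirred flask in which starting complex is dosed at a steady rate over 15.0 min without added volume, worked up at 15 min | 15 min |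
| birch | 42 mM | 1.05 equiv | a closed flask charged with all of it at once and left for 15 min | 15 min |
| cedar | 42 mM | 1.05 equiv | one stirred flow tank at steady state, fed with the mixture as stated, mean residence time 15 min |  |

- violet (time / min: complex with one exchanged / %, complex with two exchanged / %, over-reaction product / %): 2.00: 4.7, 1.6, 0; 4.00: 7.9, 1.9, 0; 6.00: 7.9, 4.9, 0; 8.00: 9.2, 6.3, 1.1; 10.0: 11.0, 6.0, 3.1; 12.0: 11.5, 7.7, 4.3; 15.0: 13.6, 7.5, 6.0
- blue (time / min: complex with one exchanged / %, complex with two exchanged / %, over-reaction product / %): 0.667: 0, 1.4, 0; 1.00: 3.2, 0, 0.3; 1.50: 1.7, 0.9, 0; 2.50: 4.6, 2.1, 0.4; 4.00: 6.8, 3.1, 0.9; 6.00: 7.8, 2.2, 0.8; 10.0: 9.4, 3.7, 2.1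
- red (time / min: complex with one exchanged / %, complex with two exchanged / %, over-reaction product / %): 1.33: 3.9, 1.7, 1.2; 2.50: 8.8, 1.3, 0; 4.00: 8.2, 3.4, 2.4; 5.00: 9.0, 5.9, 0.5; 6.00: 11.1, 7.1, 1.8; 8.00: 11.8, 8.9, 2.4; 10.0: 15.5, 10.7, 5.5

(standard deviation of a reading: 1 percentage point)

- the stated concentrations are those of everything mixed, before any reaction; amounts are the same in each set-up
- candidate steps: starting complex + incoming ligand -> leaving ligand + complex with one exchanged; complex with one exchanged + incoming ligand <-> leaving ligand + complex with two exchanged; complex with one exchanged -> over-reaction product
- the feed brings no volume worth counting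
- the earlier runs were made in a closed, stirred flask

- order of the set-ups by the share of complex with one exchanged in all that became complex with one exchanged or complex with two exchanged or over-reaction product, at the outlet or at the end, highest first (oak / elm / birch / cedar)
- share of complex with one exchanged in all that became complex with one exchanged or complex with two exchanged or over-reaction product, at the outlet or at the end, oak
- share of complex with one exchanged in all that became complex with one exchanged or complex with two exchanged or over-reaction product, at the outlet or at the end, elm
- share of complex with one exchanged in all that became complex with one exchanged or complex with two exchanged or over-reaction product, at the outlet or at the end, birch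
- share of complex with one exchanged in all that became complex with one exchanged or complex with two exchanged or over-reaction product, at the outlet or at the end, cedar

The violet run refuses that world: at 15.0 min the complex with one exchanged is 13.6% of the charge, beside 7.5% of the complex with two exchanged and 6.0% of over-reaction product. That reads as a share of 50.2%, and birch is the same flask at the same time.

Two colleagues argue at the board about the other set-ups. Ana starts from the end state: over-reaction is written one way, so given time the material ends there, and the question is how fast. Violet gained 6.0% of over-reaction product while its complex with one exchanged stood near 9.2% at mid-run, which reads as a rate of 0.0435 min⁻¹. The logarithm of two over that rate is 15.9 min, the ageing half-life, the time in which over-reaction by itself halves a portion of complex with one exchanged.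

So Ana compares mean ages. Birch forms product about evenly, so its mean age is half the time, 7.50 min. In oak and elm the fed reactant builds up in proportion to time, so the mean age is a third of it, 5.00 min. Cedar's outlet carries the full 15 min.

Ben counts competition, the selectivity factor. At 8.00 min violet holds 6.3% of the complex with two exchanged, although starting complex stood at 83.4%, more than the 9.2% of complex with one exchanged. So he puts oak, with its scarce ligand, first and elm, with its full ligand, last.

I side with Ana on elm: violet has turned over just 27.1% of its charge by the end, less than stays unreacted, so dosed starting complex piles up in elm instead of being taken on arrival. Ben I keep for oak against elm, whose ages are equal. My order runs oak, elm, birch, cedar.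

The forecast reads oak > elm > birch > cedar, with 58%, 53%, 49% and 44%, and says of elm that “late-formed product has little time to react”.

The flask gives the order oak > elm > birch > cedar, with oak 55.4%, elm 51.6%, birch 47.0%, cedar 42.3%.

    starting complex + incoming ligand → leaving ligand + complex with one exchanged (k = 0.0104 L mol⁻¹ s⁻¹)
    complex with one exchanged + incoming ligand ⇌ leaving ligand + complex with two exchanged (K = 0.440, k = 0.0574 L mol⁻¹ s⁻¹)
    complex with one exchanged → over-reaction product (k = 7.72 × 10⁻⁴ s⁻¹)

The mean ages of elm and birch, 5.00 min and 7.50 min, both lie below my ageing half-life of 15.9 min. On the flask's 15 min they count 0.334 and 0.500 ageing half-lives, and elm stands above birch, so Ben's view keeps the pair of equal age, where oak leads elm by 3.8 percentage points. In birch the second exchange, forward rate counted by itself, has a half-life of 4.6 min, shorter than the 15 min of over-reaction. Left for 150 min, oak has run 10.0 ageing half-lives, and its share stands at 5.64%.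

The readings were generated by integration with constants of no real substance; the scatter is artificial.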